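The runs stem from a simulated flask for substances that don't exist.

L comes late. At 0.625 d it reads 0% in the dawn run and 0% in the dusk run, while G in the dawn run has already lost 7.30% of its charge.

| flask | G | E | remark | time |
|---|---|---|---|---|
| dawn | 0.14 M | 29 mM (held) | run made earlier |  |
| dusk | 0.22 M | 29 mM (held) | run made earlier |  |
| flask | 0.10 M | 29 mM (held) |  | 10 d |

| run | time / d | L / % | G / % |
|---|---|---|---|
| dawn | 0.625 | 0 | 92.7 |
| dawn | 2.08 | 1.8 | 74.4 |
| dawn | 4.00 | 7.7 | 56.3 |
| dawn | 6.00 | 13.0 | 38.9 |
| dawn | 8.00 | 17.2 | 18.3 |
| dusk | 0.625 | 0 | 94.1 |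
| dusk | 1.25 | 1.5 | 89.5 |
| dusk | 2.50 | 2.5 | 83.0 |
| dusk | 4.00 | 5.5 | 70.6 |
| dusk | 8.00 | 9.6 | 49.3 |

(scatter of a reading: 1 percentage point)

- solid, in amounts per volume of the solution: G
- at the start none of E is in solution
- at the start none of G is in solution

- teal: doubling the solubility of G, all else as stated
- ochre: doubling the transfer coefficient of E, all else as stated
- violet: doubling the dissolution coefficient of G, all else as stated
- grey: doubling the saturation concentration of E, all else as stated

* L at 10 d, in percent of the G charged
* the change that raises the amount of L at 10 d, in percent of the G charged most ("none" if none brings more than 2 percentage points) (teal / ochre / violet / grey / none)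
* amount of L at 10 d, in percent of the G charged, after ochre

The flask, in slow motion, as reckoned here from those runs.

First instants: at the start neither E nor G is in solution.

Middle: solid G falls at a similar molar rate in both runs, 0.0141 M d⁻¹ at dawn and 0.0134 M d⁻¹ at dusk. At that dawn rate the flask's charge lasts 7.08 d, shorter than the time asked. Dividing the rate of L by the rate of loss of G removes time. From 4.00 d to 8.00 d in the dawn run, the readings show L gaining 25.0% of the G lost, and from 2.50 d to 8.00 d in the dusk run 21.1%, a mean share, as read, of 23.0%. The rest of the lost G is not read as L. L gained per unit of lost G not read as L is the odds of L, a selectivity factor: 0.299.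

End: past 7.08 d the reckoned solid is gone, and dissolved G drains through the same fork, on this reckoning's assumption. So this reckoning puts L at 10 d near the share itself, 23.0% of the charge.

Ochre and grey act on dissolved E. If L's path goes with dissolved E and ochre at most doubles it, the odds at most double, and this reckoning puts L after ochre at no more than 37.4%. This reckoning picks grey.

The forecast gives 28% (24% to 33%), grey as the best change, and 45% (36% to 56%) after ochre: “Doubling E saturation doubles L, since the system is linear in E.” Its ochre figure stands above the figure reckoned here.

The flask gives 24.1% at 10 d. The best change is grey, with a gain of 9.4 percentage points, more than the 4.9 points of ochre, which ends at 28.9%.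

    E ⇌ Q, rate k1*(csat - [Q]) (kL = 0.0690 h⁻¹)
    D + Q → L (k = 0.550 L mol⁻¹ h⁻¹)
    D → X (k = 0.0210 h⁻¹)
    G ⇌ D, rate k4*(cs4 - [D]) while solid is left; crystals form when [D] > cs4 (solubility = 0.0570 M, k = 0.0150 h⁻¹)
    2 Q → J (k = 3.20 L mol⁻¹ h⁻¹)

In the flask, D goes to L at 0.55 L mol⁻¹ h⁻¹ times Q and to X at 0.021 h⁻¹, and with Q at 0.0130 M at 10.0 d the ratio of these rates is 0.340, beside the odds of 0.299 read from the runs. L over X stands at 0.328 in the flask at 10.0 d and at 0.324 in the same flask read at 2.50 d.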